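**Strategy.** Oxane C2 carries the ring oxygen O1 and the pyridone, so it is an aldehyde-level carbon, and pyridone C3 is the nucleophilic carbon of a vinylogous acid between C2=O and C4–OH. Everything rests on joining these two atoms last: a domino Knoevenagel condensation/oxa-Michael addition between the free 1,4-dihydroxy-5-phenylpyridone and a trienyl lactol (a masked δ-hydroxy aldehyde carrying the C3 methyl stereocentre, the Z-exocyclic alkene and the whole side chain). In one operation it forms the C–C bond, closes the oxane through an ortho-quinone methide and sets C2 trans to C3, converging lactol anomers and quinone methide isomers on one diastereomer. No protecting group is carried into or out of this step.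

Key step: step 10

Remark: the N-hydroxypyridone is written throughout as the 1-hydroxy-2-pyridone tautomer, and (R)-2-methylbutan-1-ol and (S)-3-bromo-2-methylpropan-1-ol are taken as purchasable single enantiomers.

Step 1
Reactants: 1 5-bromo-2,4-dichloropyridine
Product: 2 2,4-bis(benzyloxy)-5-bromopyridine
Conditions: BnOH, NaH, DMF, 0 → 80 °C
Reagents that add atoms: benzyl alcohol (as sodium benzyl oxide), OCc1ccccc1
Why: Double nucleophilic aromatic substitution (SNAr) displaces the two chlorides that sit ortho and para to the ring nitrogen, while the unactivated bromide at C5 stays for the coupling.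

Step 2
Reactants: 2 2,4-bis(benzyloxy)-5-bromopyridine; 3 phenylboronic acid
Product: 4 2,4-bis(benzyloxy)-5-phenylpyridine
Conditions: Pd(PPh3)4 (cat.), K2CO3, 1,4-dioxane/H2O, 90 °C
Reagents that add atoms: none
Why: Suzuki–Miyaura coupling at the only carbon–halogen bond installs the 5-phenyl group, and the benzyl ethers are inert.

Step 3
Reactants: 4 2,4-bis(benzyloxy)-5-phenylpyridine
Product: 5 2,4-bis(benzyloxy)-5-phenylpyridine 1-oxide
Conditions: mCPBA, CH2Cl2, 0 → 23 °C
Reagents that add atoms: mCPBA, OOC(=O)c1cccc(Cl)c1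
Why: Peracid N-oxidation of the electron-rich 2,4-dialkoxypyridine makes the N–O bond before any alkene is present in the synthesis.

Step 4
Reactants: 5 2,4-bis(benzyloxy)-5-phenylpyridine 1-oxide
Product: 6 1,4-dihydroxy-5-phenylpyridin-2(1H)-one
Conditions: H2 (1 atm), Pd/C (palladium on carbon), MeOH/THF, 23 °C
Reagents that add atoms: none
Why: Hydrogenolysis removes both benzyl groups and the 2-hydroxypyridine N-oxide tautomerises to the cyclic hydroxamic acid, whose N–O bond should survive these mild conditions.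

Step 5
Reactants: 7 (R)-2-methylbutan-1-ol
Product: 9 (2E,4R)-4-methylhex-2-enal, via (R)-2-methylbutanal 8 (not isolated)
Conditions: TEMPO (cat.), KBr, NaOCl, NaHCO3, CH2Cl2/H2O, 0 °C; dried organic phase, then Ph3P=CHCHO, toluene, 70 °C
Reagents that add atoms: (triphenylphosphoranylidene)acetaldehyde, O=CC=P(c1ccccc1)(c1ccccc1)c1ccccc1
Why: TEMPO/hypochlorite oxidation should give the volatile, configurationally labile aldehyde without epimerisation, and the stabilised ylide traps it at once in an E-selective Wittig reaction, the stereocentre coming unchanged from 7.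

Step 6
Reactants: 9 (2E,4R)-4-methylhex-2-enal
Product: 10 4,4,5,5-tetramethyl-2-[(1E,3E,5R)-5-methylhepta-1,3-dien-1-yl]-1,3,2-dioxaborolane
Conditions: Cl2CHBpin, CrCl2, LiI, THF, 23 °C
Reagents that add atoms: 2-(dichloromethyl)-4,4,5,5-tetramethyl-1,3,2-dioxaborolane, ClC(Cl)B1OC(C)(C)C(C)(C)O1
Why: Takai-type olefination with the geminal dichromium reagent from the dihalomethylboronate converts the enal into the E-alkenylboronate without touching the existing E-alkene or the stereocentre.

Step 7
Reactants: 11 (S)-3-bromo-2-methylpropan-1-ol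
Product: 13 (S)-3-bromo-1,1-dimethoxy-2-methylpropane, via (S)-3-bromo-2-methylpropanal 12 (not isolated)
Conditions: Dess–Martin periodinane, CH2Cl2, 0 → 23 °C; then HC(OMe)3, MeOH, p-TsOH (cat.), 0 → 23 °C
Reagents that add atoms: trimethyl orthoformate, COC(OC)OC; methanol, CO
Why: Dess–Martin oxidation is base-free (base would eliminate HBr) and immediate acid-catalysed acetalisation with the orthoformate masks the aldehyde before its α-stereocentre, carried from 11, can enolise.

Step 8
Reactants: 13 (S)-3-bromo-1,1-dimethoxy-2-methylpropane; 14 prop-2-yn-1-ol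
Product: 18 (3R,5Z)-5-(iodomethylidene)-3-methyloxan-2-ol, via Grignard reagent 15 (not isolated), via alkenylmagnesium chelate 16 (not isolated), via hydroxy acetal iodide 17 (not isolated)
Conditions: 13, Mg, THF, 30 °C; 14 + iPrMgCl, THF, 0 °C; combined, CuI (cat.), THF, −10 → 23 °C; I2, −20 → 0 °C; aq. Na2S2O3, then 1 M HCl, THF, 23 °C
Reagents that add atoms: iodine, II; water, O
Why: Copper-catalysed anti-carbomagnesiation of the propargylic alkoxide puts the alkyl group on the inner alkyne carbon and magnesium in a five-membered chelate cis to CH2O, iodinolysis with retention gives the Z-iodoalkene, and acid hydrolysis of the dimethyl acetal closes the six-membered lactol with the C3 stereocentre carried from 13.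

Step 9
Reactants: 18 (3R,5Z)-5-(iodomethylidene)-3-methyloxan-2-ol; 10 4,4,5,5-tetramethyl-2-[(1E,3E,5R)-5-methylhepta-1,3-dien-1-yl]-1,3,2-dioxaborolane
Product: 19 (3R,5Z)-3-methyl-5-[(2E,4E,6R)-6-methylocta-2,4-dien-1-ylidene]oxan-2-ol
Conditions: Pd(OAc)2 (cat.), SPhos, K3PO4, THF/H2O, 23 °C, dark
Reagents that add atoms: none
Why: Suzuki–Miyaura coupling of alkenyl iodide and dienylboronate proceeds with retention at both partners and should give the Z,E,E-triene, the lactol being tolerated by the mild phosphate base at room temperature.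

Step 10
Reactants: 19 (3R,5Z)-3-methyl-5-[(2E,4E,6R)-6-methylocta-2,4-dien-1-ylidene]oxan-2-ol; 6 1,4-dihydroxy-5-phenylpyridin-2(1H)-one
Product: 21 1,4-dihydroxy-3-[(2R,3R,5Z)-3-methyl-5-[(2E,4E,6R)-6-methylocta-2,4-dien-1-ylidene]oxan-2-yl]-5-phenylpyridin-2(1H)-one (CNP0190742.3), via quinone methide 20 (not isolated)
Conditions: EDDA (ethylenediammonium diacetate, cat.), EtOH, 40 °C, Ar, dark
Reagents that add atoms: none
Why: The lactol opens to the δ-hydroxy aldehyde, which condenses at C3 of pyridone 6 (Knoevenagel, amine-salt catalysis) to form the C–C bond and the 3-alkylidene-pyridine-2,4-dione (ortho-quinone methide) 20, whose C6 hydroxyl then adds to the exocyclic carbon and restores the aromatic pyridone. The closest known reaction type is the domino Knoevenagel/oxa-Michael reaction of cyclic 1,3-dicarbonyl compounds and 4-hydroxy-2-pyridones with hydroxy aldehydes and lactols. The oxane ring closes in the 6-exo-trig mode by O1–C2 bond formation. The new stereocentre C2 is controlled by the C3 methyl group: allylic strain holds C3–H in the plane of the quinone methide, so the oxygen attacks through a chair with methyl and pyridone both equatorial, giving the 2,3-trans (2R,3R) ring. The closure is reversible (retro-oxa-Michael), so both lactol anomers, both geometries of 20 and any cis adduct should converge on this most stable diastereomer. The step needs ring closure to outrun addition of a second pyridone to 20 and tautomerisation of 20 at C3, which the tethered hydroxyl, the 1:1 stoichiometry and the buffered non-basic medium should secure, while the triene is insulated from 20 by the sp3 carbon C4.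

**Compound list**

1 | 5-bromo-2,4-dichloropyridine | Clc1cc(Cl)c(Br)cn1 | starting material
2 | 2,4-bis(benzyloxy)-5-bromopyridine | Brc1cnc(OCc2ccccc2)cc1OCc1ccccc1 | intermediate
3 | phenylboronic acid | OB(O)c1ccccc1 | starting material
4 | 2,4-bis(benzyloxy)-5-phenylpyridine | c1ccc(-c2cnc(OCc3ccccc3)cc2OCc2ccccc2)cc1 | intermediate
5 | 2,4-bis(benzyloxy)-5-phenylpyridine 1-oxide | [O-][n+]1cc(-c2ccccc2)c(OCc2ccccc2)cc1OCc1ccccc1 | intermediate
6 | 1,4-dihydroxy-5-phenylpyridin-2(1H)-one | O=c1cc(O)c(-c2ccccc2)cn1O | intermediate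
7 | (R)-2-methylbutan-1-ol | CC[C@@H](C)CO | starting material
8 | (R)-2-methylbutanal (formed in situ) | CC[C@@H](C)C=O | intermediate
9 | (2E,4R)-4-methylhex-2-enal | CC[C@@H](C)/C=C/C=O | intermediate
10 | 4,4,5,5-tetramethyl-2-[(1E,3E,5R)-5-methylhepta-1,3-dien-1-yl]-1,3,2-dioxaborolane | CC[C@@H](C)/C=C/C=C/B1OC(C)(C)C(C)(C)O1 | intermediate
11 | (S)-3-bromo-2-methylpropan-1-ol | OC[C@H](C)CBr | starting material
12 | (S)-3-bromo-2-methylpropanal (formed in situ) | O=C[C@H](C)CBr | intermediate
13 | (S)-3-bromo-1,1-dimethoxy-2-methylpropane | COC(OC)[C@H](C)CBr | intermediate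
14 | prop-2-yn-1-ol (propargyl alcohol) | C#CCO | starting material
15 | [(2S)-3,3-dimethoxy-2-methylpropyl]magnesium bromide (formed in situ) | COC(OC)[C@H](C)C[Mg]Br | intermediate
16 | (Z)-3-(bromomagnesio)-2-[(2R)-3,3-dimethoxy-2-methylpropyl]prop-2-en-1-ol chloromagnesium alkoxide, magnesium on the alkene cis to CH2O (formed in situ) | Br[Mg]/C=C(\CO[Mg]Cl)C[C@@H](C)C(OC)OC | intermediate
17 | (2Z)-2-[(2R)-3,3-dimethoxy-2-methylpropyl]-3-iodoprop-2-en-1-ol (formed in situ) | I/C=C(\CO)C[C@@H](C)C(OC)OC | intermediate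
18 | (3R,5Z)-5-(iodomethylidene)-3-methyloxan-2-ol, mixture of anomers | I/C=C1\COC(O)[C@H](C)C1 | intermediate
19 | (3R,5Z)-3-methyl-5-[(2E,4E,6R)-6-methylocta-2,4-dien-1-ylidene]oxan-2-ol, mixture of anomers | CC[C@@H](C)/C=C/C=C/C=C1\COC(O)[C@H](C)C1 | intermediate
20 | 1-hydroxy-3-[(2R,4Z,6E,8E,10R)-4-(hydroxymethyl)-2,10-dimethyldodeca-4,6,8-trien-1-ylidene]-5-phenylpyridine-2,4(1H,3H)-dione, both geometries at the ring alkylidene (formed in situ) | CC[C@@H](C)/C=C/C=C/C=C(\CO)C[C@@H](C)C=C1C(=O)C(-c2ccccc2)=CN(O)C1=O | intermediate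
21 | 1,4-dihydroxy-3-[(2R,3R,5Z)-3-methyl-5-[(2E,4E,6R)-6-methylocta-2,4-dien-1-ylidene]oxan-2-yl]-5-phenylpyridin-2(1H)-one | CC[C@@H](C)/C=C/C=C/C=C1\CO[C@@H](c2c(O)c(-c3ccccc3)cn(O)c2=O)[C@H](C)C1 | target

**Count and risks**

Total step count: 10. Longest linear sequence: 5 steps (steps 1, 2, 3, 4 and 10).

Most likely to fail, in this order:

Step 10. The free N-hydroxy group, a cyclic hydroxamic acid, may divert the quinone methide into O-adducts or bind the amine salt, the condensation may stall at 2:1 pyridone adducts, and prolonged equilibration may erode C3 through tautomerisation of the quinone methide. The fallback makes the N–O bond after the ring-forming step and sets out from 4 and 19. Hydrogenolysis of 4 (H2, Pd/C) would give 4-hydroxy-5-phenylpyridin-2(1H)-one F1. Its Knoevenagel/oxa-Michael union with 19 (Et3N, EtOH, 23 → 60 °C) would give the N–H analogue of the target, 4-hydroxy-3-[(2R,3R,5Z)-3-methyl-5-[(2E,4E,6R)-6-methylocta-2,4-dien-1-ylidene]oxan-2-yl]-5-phenylpyridin-2(1H)-one F2. Persilylation (HMDS, TMSCl) would give the 2,4-bis(trimethylsilyloxy)pyridine F3, and oxidation at nitrogen with MoO(O2)2·pyridine·HMPA followed by aqueous work-up would come back to the route at 21.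

Step 8. The β-branched, acetal-bearing Grignard reagent may add too slowly to the propargylic alkoxide and be consumed instead by Wurtz coupling or by 1,3-elimination of methoxide, so that little alkenylmagnesium forms. The fallback replaces carbometalation by olefination and sp3–sp2 cross-coupling and sets out from 9 and 13. A second Wittig homologation of 9 (Ph3P=CHCHO) would give (2E,4E,6R)-6-methylocta-2,4-dienal F4. Horner–Wadsworth–Emmons reaction with ethyl 2-[bis(2,2,2-trifluoroethoxy)phosphoryl]-2-bromoacetate (t-BuOK, 18-crown-6, THF, −78 °C) would give ethyl (2E,4E,6E,8R)-2-bromo-8-methyldeca-2,4,6-trienoate F5, with the ester cis to the chain. Zinc insertion into 13 (Zn, LiCl, THF, 50 °C) would give bromo[(2S)-3,3-dimethoxy-2-methylpropyl]zinc F6. Negishi coupling of F5 with F6 (Pd(PPh3)4, THF) should proceed with retention to ethyl (2Z,4E,6E,8R)-2-[(2R)-3,3-dimethoxy-2-methylpropyl]-8-methyldeca-2,4,6-trienoate F7. Reduction with iBu2AlH would give (2Z,4E,6E,8R)-2-[(2R)-3,3-dimethoxy-2-methylpropyl]-8-methyldeca-2,4,6-trien-1-ol F8, and mild hydrolysis (PPTS, acetone/H2O, 23 °C) would close the lactol and come back to the route at 19, so that 18 and step 9 are bypassed.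

Step 9. Under the aqueous phosphate conditions the lactol may epimerise at C3 through its open hydroxy aldehyde form, and the dienylboronate may undergo protodeboronation or alkene isomerisation. The fallback is a base-free Stille coupling and sets out from 9 and 18. Chromium-mediated stannyl olefination of 9 (CrCl2, Bu3SnCHBr2, LiI, THF/DMF) would give tributyl[(1E,3E,5R)-5-methylhepta-1,3-dien-1-yl]stannane F9, which would couple with 18 under neutral conditions (Pd2(dba)3, AsPh3, NMP, 23 °C) and come back to the route at 19.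

Further compounds
F1 | step 10 | 4-hydroxy-5-phenylpyridin-2(1H)-one | O=c1cc(O)c(-c2ccccc2)c[nH]1
F2 | step 10 | 4-hydroxy-3-[(2R,3R,5Z)-3-methyl-5-[(2E,4E,6R)-6-methylocta-2,4-dien-1-ylidene]oxan-2-yl]-5-phenylpyridin-2(1H)-one | CC[C@@H](C)/C=C/C=C/C=C1\CO[C@@H](c2c(O)c(-c3ccccc3)c[nH]c2=O)[C@H](C)C1
F3 | step 10 | 3-[(2R,3R,5Z)-3-methyl-5-[(2E,4E,6R)-6-methylocta-2,4-dien-1-ylidene]oxan-2-yl]-5-phenyl-2,4-bis(trimethylsilyloxy)pyridine | CC[C@@H](C)/C=C/C=C/C=C1\CO[C@@H](c2c(O[Si](C)(C)C)c(-c3ccccc3)cnc2O[Si](C)(C)C)[C@H](C)C1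
F4 | step 8 | (2E,4E,6R)-6-methylocta-2,4-dienal | CC[C@@H](C)/C=C/C=C/C=O
F5 | step 8 | ethyl (2E,4E,6E,8R)-2-bromo-8-methyldeca-2,4,6-trienoate | CC[C@@H](C)/C=C/C=C/C=C(/Br)C(=O)OCC
F6 | step 8 | bromo[(2S)-3,3-dimethoxy-2-methylpropyl]zinc | COC(OC)[C@H](C)C[Zn]Br
F7 | step 8 | ethyl (2Z,4E,6E,8R)-2-[(2R)-3,3-dimethoxy-2-methylpropyl]-8-methyldeca-2,4,6-trienoate | CC[C@@H](C)/C=C/C=C/C=C(/C[C@@H](C)C(OC)OC)C(=O)OCC
F8 | step 8 | (2Z,4E,6E,8R)-2-[(2R)-3,3-dimethoxy-2-methylpropyl]-8-methyldeca-2,4,6-trien-1-ol | CC[C@@H](C)/C=C/C=C/C=C(\CO)C[C@@H](C)C(OC)OC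
F9 | step 9 | tributyl[(1E,3E,5R)-5-methylhepta-1,3-dien-1-yl]stannane | CC[C@@H](C)/C=C/C=C/[Sn](CCCC)(CCCC)CCCC
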